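The amber run shows how much target appears as starting material is lost; north-east and north differ from it in their charge of solid first nucleophile, in time and, for north, in temperature.

all flasks: starting material 0.25 M; second nucleophile 0.625 M
- amber: solid first nucleophile 0.22 M; temperature 50 °C; run made earlier
- north-east: solid first nucleophile 0.150 M; temperature 50 °C; time 4.0 h
- north: solid first nucleophile 0.150 M; temperature 65 °C; time 4.0 h

- amber (time / min: target / %, starting material / %): 6.00: 0.8, 91.5; 12.0: 3.7, 84.3; 20.0: 5.5, 74.4; 25.0: 7.7, 69.4

(scatter of a reading: 0.3 percentage points)

- at the start none of the solid first nucleophile is in solution
- the earlier runs do not show what temperature does; that part of a forecast is a guess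
- a reading or a percentage of target counts all its forms, free or not

* which flask leads in amount of target, in percent of the starting material charged ("all alike" within 1.5 percentage points) (north-east / north / all alike)
* how much target is there at the end, in percent of the starting material charged: north-east
* how much target is there at the end, in percent of the starting material charged: north

By 25.0 min the amber run has lost 30.6% of its starting material and holds 7.7% target. Their ratio, 25.2%, is the capture share, a selectivity: target gained per starting material lost. The same ratio reads 9.41% at 6.00 min, but 23.6% and 21.5% at 12.0 min and 20.0 min, so this reckoning treats it as level from there on and takes the rest of the lost starting material as gone elsewhere.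

The ledger is kept on the reagent charged in the smaller amount: in north-east, 0.150 M solid first nucleophile against 0.25 M starting material. Continued first order, the amber fall leaves 3.00% starting material at 4.0 h. Assuming the share holds, target in north-east reaches 24.4%. On this reckoning that draws 0.0610 M from the charge, so 0.0890 M stays unused. For north the same figure is a guess, since the share was read at 50 °C.

The forecast gives 57% for north-east, 57% for north and all alike, on the ground that the first nucleophile is the smaller charge, “so it caps target at about 60%”. It stands higher than this reckoning.

The flasks give 25.5% in north-east and 13.6% in north, crystals counted, so north-east leads.

    crystals ⇌ target, rate k1*(cs1 - [target]) while solid is left; crystals form when [target] > cs1 (solubility = 29.0 mM, k = 0.00280 /s)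
    first nucleophile + intermediate → target (k = 0.150 /M/s, Ea = 42.0 kJ/mol)
    second nucleophile + intermediate → other capture product (k = 0.0450 /M/s, Ea = 73.0 kJ/mol)
    solid first nucleophile ⇌ first nucleophile, rate k4*(cs4 - [first nucleophile]) while solid is left; crystals form when [first nucleophile] > cs4 (solubility = 0.140 M, k = 0.00260 /s)
    starting material → intermediate (k = 2.40 × 10⁻⁴ /s, Ea = 95.0 kJ/mol)
    intermediate → solvolysis product (k = 0.0180 /s, Ea = 93.0 kJ/mol)
    (constants at 50 °C)

North-east ends with 3.2% starting material, so its share reads 26.3% against 25.2% from amber. Its books close with 0.0638 M in target, c(first nucleophile) of 0.0862 M and solid first nucleophile at 0%, against 0.150 M charged. North reads 13.6%, about half of the amber share. North has come to rest: starting material is at 0% by 4.00 h, and at 40.0 h target stands at 13.6%. North-east has nearly come to rest: target reaches 26.3% at 40.0 h, 0.80 percentage points more.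

A neighbour, north with 0.62 M starting material, is reckoned with north's share: 0.0846 M target, leaving 0.0654 M first nucleophile. That flask ends with 12.5% target, which is 0.0775 M, and 0.0724 M first nucleophile.

The readings were generated by integration on assumed constants.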